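**Retrosynthetic overview**

1. Ring C is numbered C1 (quaternary: methyl, styryl), C2, C3, C4(methyl)=C5, C6 (H, aryl). The route rests on one feature: O1 of coumarin B (on the aryl bound to C6) and the styryl α-carbon on C1 are cis and 1,4-related across the C1–C6 bond. Both can therefore sit in a δ-lactone, a temporary 5-methoxycoumarin whose C3=C4 alkene is C1=C6.
2. Late stage: the pyranone of coumarin B is closed by ortho-formylation and Wittig lactonisation; coumarin A is attached whole by a Heck reaction on a vinyl group; the vinyl group comes from the lactone carbonyl by reduction and methylenation.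
3. Middle stage: the C4=C5 alkene comes from SE2′ protodesilylation of a C5-silyl, C3=C4 allylsilane; the C1 methyl comes from alkylation of the lactone enolate after reductive removal of a C1 sulfone.
4. Key disconnection: C1–C2 and C5–C6, by [4+2] cycloaddition of 5-methoxy-3-(phenylsulfonyl)coumarin with (E)-1-silyl-2-methylbutadiene under a chiral copper Lewis acid.
5. Ring order: temporary pyranone (Knoevenagel), ring C (Diels–Alder), temporary lactone opened, coumarin A attached preformed, pyranone of coumarin B last.

Key step: step 4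

**Assumptions and numbering**

- The facial sense of the copper–bis(oxazoline) catalyst toward this sulfonyl lactone chelate cannot be predicted with confidence. The ligand, 2,2′-(propane-2,2-diyl)bis(4-tert-butyl-4,5-dihydrooxazole) ("t-Bu-box"), is to be used as the enantiomer that proves to give the (6aR,10aR) adduct.
- The configuration at the silyl-bearing carbon C10 is left open, because step 7 removes that centre.
- In the tricyclic intermediates (benzo[c]chromene numbering), C6a, C7, C8, C9, C10 and C10a are C1, C2, C3, C4, C5 and C6 of ring C.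

**Route**

Step 1
Reactants: 1 2-hydroxy-6-methoxybenzaldehyde; 2 methyl 2-(phenylsulfonyl)acetate
Product: 4 5-methoxy-3-(phenylsulfonyl)-2H-chromen-2-one, via Knoevenagel acrylate 3 (not isolated)
Conditions: piperidine (cat.), AcOH (cat.), EtOH, reflux
Reagents that add atoms: none
Why: Knoevenagel condensation of the aldehyde with the doubly activated methylene of 2 is followed by attack of the ortho-hydroxyl on the methyl ester, the standard entry to 3-sulfonylcoumarins; no stereocentre is formed.

Step 2
Reactants: 5 3-methyl-2,5-dihydrothiophene 1,1-dioxide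
Product: 7 3-methyl-2-(trimethylsilyl)-2,5-dihydrothiophene 1,1-dioxide (racemic), via 2-lithio sulfolene 6 (not isolated)
Conditions: Me3SiCl, then LiN(SiMe3)2 added slowly, THF, −78 °C
Reagents that add atoms: chlorotrimethylsilane, C[Si](C)(C)Cl
Why: α-Sulfonyl metalation of a 3-sulfolene with in situ silylation should occur at C2 and not at C5, because the C2 allyl anion keeps the methyl group on its central carbon, and the anion is silylated before the ring can open; the new centre is racemic and is destroyed in step 3, and any C5-silylated isomer is removed at this stage.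

Step 3
Reactants: 7 3-methyl-2-(trimethylsilyl)-2,5-dihydrothiophene 1,1-dioxide
Product: 8 (E)-trimethyl(2-methylbuta-1,3-dien-1-yl)silane
Conditions: neat, NaHCO3, 130 °C, diene distilled out as it forms
Reagents that add atoms: none
Why: Cheletropic extrusion of SO2 from a 2-substituted 3-sulfolene is disrotatory with the C2 substituent turning outward, which should give the E-1-silyl diene only.

Step 4
Reactants: 4 5-methoxy-3-(phenylsulfonyl)-2H-chromen-2-one; 8 (E)-trimethyl(2-methylbuta-1,3-dien-1-yl)silane
Product: 9 (6aR,10aR)-1-methoxy-9-methyl-6a-(phenylsulfonyl)-10-(trimethylsilyl)-6a,7,10,10a-tetrahydro-6H-benzo[c]chromen-6-one (cis ring fusion; C10 not defined)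
Conditions: Cu(SbF6)2·t-Bu-box (15 mol %; enantiomer chosen for the configuration of 9), 4 Å MS, CH2Cl2, −20 °C to rt
Reagents that add atoms: none
Why: Proposed new method: the cationic divalent copper–bis(oxazoline) complex should hold the lactone carbonyl and one sulfonyl oxygen of 4 in a six-membered chelate and so lower the LUMO of the C3=C4 alkene, to which diene 8 adds in a concerted, asynchronous normal-demand [4+2] cycloaddition. The closest known reaction types are thermal and Lewis-acid Diels–Alder additions to 3-acceptor-substituted coumarins and copper–bis(oxazoline) catalysis of two-point-binding dienophiles; their combination on a 3-sulfonylcoumarin is new. Ring C closes by intermolecular [4+2] annulation, the C10a–C10 and C6a–C7 bonds forming on one face of the dienophile and suprafacially on the s-cis diene. C6a and C10a are cis because the dienophile is a ring Z-alkene, their absolute configuration is set by the tert-butyl groups of the ligand, which screen one face of the chelated coumarin, and C10 follows from the expected ring-endo approach of the E-diene (silicon trans to H-10a) but is removed in step 7. The step needs "para" regiochemistry and π-face selectivity: the first is secured by the diene, whose silicon-bearing terminus is the nucleophilic one because bonding there leaves the developing positive charge on the methyl-bearing carbon β to silicon, and the second rests on the rigid chelate.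

Step 5
Reactants: 9 (6aR,10aR)-1-methoxy-9-methyl-6a-(phenylsulfonyl)-10-(trimethylsilyl)-6a,7,10,10a-tetrahydro-6H-benzo[c]chromen-6-one
Product: 11 (10aR)-1-methoxy-9-methyl-10-(trimethylsilyl)-6a,7,10,10a-tetrahydro-6H-benzo[c]chromen-6-one (C6a and C10 not defined), via samarium enolate 10 (not isolated)
Conditions: SmI2 (2.5 equiv), THF–MeOH, −78 °C
Reagents that add atoms: none
Why: Samarium diiodide cleaves the C–S bond of an α-sulfonyl lactone by two single-electron transfers (reductive desulfonylation) and methanol protonates the enolate; C6a need not be controlled here because step 6 re-forms it, and C10a is untouched.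

Step 6
Reactants: 11 (10aR)-1-methoxy-9-methyl-10-(trimethylsilyl)-6a,7,10,10a-tetrahydro-6H-benzo[c]chromen-6-one
Product: 13 (6aS,10aS)-1-methoxy-6a,9-dimethyl-10-(trimethylsilyl)-6a,7,10,10a-tetrahydro-6H-benzo[c]chromen-6-one (cis-fused; C10 not defined), via lithium enolate 12 (not isolated)
Conditions: LiN(i-Pr)2, THF, −78 °C; then MeI, DMPU, −78 to −40 °C
Reagents that add atoms: iodomethane, CI
Why: Alkylation of a ring-fusion lactone enolate: MeI should approach C6a from the face that carries the small H-10a, away from C10 and its silyl group, so the methyl group ends cis to H-10a and the lactone carbonyl stays cis to the aryl carbon.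

Step 7
Reactants: 13 (6aS,10aS)-1-methoxy-6a,9-dimethyl-10-(trimethylsilyl)-6a,7,10,10a-tetrahydro-6H-benzo[c]chromen-6-one
Product: 14 (6aS,10aS)-1-methoxy-6a,9-dimethyl-6a,7,8,10a-tetrahydro-6H-benzo[c]chromen-6-one
Conditions: CF3CO2H (2 equiv), CH2Cl2, 0 °C; aqueous work-up
Reagents that add atoms: none
Why: Acid-mediated SE2′ protodesilylation of an allylsilane: the proton adds to C8 while positive charge builds at the methyl-bearing C9 β to silicon, and loss of silicon leaves the C9=C10 alkene (C4=C5 of ring C) without touching C6a or C10a.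

Step 8
Reactants: 14 (6aS,10aS)-1-methoxy-6a,9-dimethyl-6a,7,8,10a-tetrahydro-6H-benzo[c]chromen-6-one
Product: 15 (6aS,10aS)-1-methoxy-6a,9-dimethyl-6a,7,8,10a-tetrahydro-6H-benzo[c]chromen-6-ol (lactol; both C6 epimers)
Conditions: i-Bu2AlH (1.2 equiv), CH2Cl2, −78 °C; aq. KNaC4H4O6
Reagents that add atoms: none
Why: Half-reduction of a lactone with i-Bu2AlH at −78 °C should stop at the hemiacetal oxidation level, as is established for dihydrocoumarins, and the α-quaternary centre cannot epimerise.

Step 9
Reactants: 15 (6aS,10aS)-1-methoxy-6a,9-dimethyl-6a,7,8,10a-tetrahydro-6H-benzo[c]chromen-6-ol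
Product: 17 2-[(1R,6R)-6-ethenyl-3,6-dimethylcyclohex-2-en-1-yl]-3-methoxyphenol, via ring-opened hydroxy aldehyde 16 (not isolated)
Conditions: Ph3PCH3Br (4 equiv), KOt-Bu, THF, 0 to 50 °C
Reagents that add atoms: methyltriphenylphosphonium bromide, C[P+](c1ccccc1)(c1ccccc1)c1ccccc1.[Br-]
Why: Under base the lactol opens to aldehyde 16, and Wittig methylenation with excess Ph3P=CH2 (one equivalent is taken by the phenol) should give the vinyl group; the aldehyde has no α-hydrogen, so C1 of ring C is safe.

Step 10
Reactants: 18 7-hydroxy-2H-chromen-2-one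
Product: 19 7-hydroxy-8-iodo-2H-chromen-2-one
Conditions: I2, KI, 20% aq. NH3, rt; then aq. HCl
Reagents that add atoms: iodine, II
Why: Electrophilic aromatic iodination of the phenoxide in aqueous ammonia is expected to favour C8, the position between the phenoxide carbon and the carbon bearing the ring oxygen; the minor 6-iodo isomer is removed by crystallisation.

Step 11
Reactants: 19 7-hydroxy-8-iodo-2H-chromen-2-one
Product: 20 8-iodo-7-methoxy-2H-chromen-2-one
Conditions: MeI, K2CO3, acetone, reflux
Reagents that add atoms: iodomethane, CI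
Why: Williamson O-methylation of the acidic 7-hydroxyl, which the lactone and the aryl iodide tolerate.

Step 12
Reactants: 17 2-[(1R,6R)-6-ethenyl-3,6-dimethylcyclohex-2-en-1-yl]-3-methoxyphenol; 20 8-iodo-7-methoxy-2H-chromen-2-one
Product: 21 8-[(E)-2-[(1R,2R)-2-(2-hydroxy-6-methoxyphenyl)-1,4-dimethylcyclohex-3-en-1-yl]ethenyl]-7-methoxy-2H-chromen-2-one
Conditions: Pd(OAc)2 (10 mol %), n-Bu4NCl, NaHCO3, DMF, 85 °C
Reagents that add atoms: none
Why: Mizoroki–Heck reaction under ligand-free phase-transfer conditions: the aryl group adds to the unsubstituted vinyl terminus, and because the neighbouring carbon is quaternary the only syn β-hydrogen is the benzylic one, which should give the E-styrene without alkene migration.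

Step 13
Reactants: 21 8-[(E)-2-[(1R,2R)-2-(2-hydroxy-6-methoxyphenyl)-1,4-dimethylcyclohex-3-en-1-yl]ethenyl]-7-methoxy-2H-chromen-2-one
Product: 23 2-hydroxy-4-methoxy-3-[(1R,6R)-6-[(E)-2-(7-methoxy-2-oxo-2H-chromen-8-yl)ethenyl]-3,6-dimethylcyclohex-2-en-1-yl]benzaldehyde, via salicyl alcohol 22 (not isolated)
Conditions: MgCl2, Et3N, (CH2O)n, MeCN, 75 °C; aq. HCl
Reagents that add atoms: paraformaldehyde (formaldehyde), C=O
Why: Casnati–Skattebøl ortho-formylation: formaldehyde is delivered to the only free position ortho to the magnesium-bound phenol oxygen (also para to the methoxy group) to give 22, which a second equivalent of formaldehyde oxidises to the aldehyde by hydride transfer.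

Step 14
Reactants: 23 2-hydroxy-4-methoxy-3-[(1R,6R)-6-[(E)-2-(7-methoxy-2-oxo-2H-chromen-8-yl)ethenyl]-3,6-dimethylcyclohex-2-en-1-yl]benzaldehyde
Product: 25 7-methoxy-8-[(E)-2-[(1R,2R)-2-(7-methoxy-2-oxo-2H-chromen-8-yl)-1,4-dimethylcyclohex-3-en-1-yl]ethenyl]-2H-chromen-2-one, via ester ylide 24 (not isolated)
Conditions: Ph3P=C=C=O, toluene, 90 °C
Reagents that add atoms: (triphenylphosphoranylidene)ketene, O=C=C=P(c1ccccc1)(c1ccccc1)c1ccccc1
Why: Wittig lactonisation: the phenol adds to the ketene ylide to give ester ylide 24, whose intramolecular Wittig reaction with the ortho aldehyde can only give the cis alkene of the pyranone, at a temperature well below that at which the 1,5-diene around C1–C6 could rearrange.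

**Compound list**

1 | 2-hydroxy-6-methoxybenzaldehyde | COc1cccc(O)c1C=O | starting material
2 | methyl 2-(phenylsulfonyl)acetate | COC(=O)CS(=O)(=O)c1ccccc1 | starting material
3 | methyl 3-(2-hydroxy-6-methoxyphenyl)-2-(phenylsulfonyl)prop-2-enoate (alkene geometry not fixed) | COC(=O)C(=Cc1c(O)cccc1OC)S(=O)(=O)c1ccccc1 | intermediate
4 | 5-methoxy-3-(phenylsulfonyl)-2H-chromen-2-one | COc1cccc2oc(=O)c(S(=O)(=O)c3ccccc3)cc12 | intermediate
5 | 3-methyl-2,5-dihydrothiophene 1,1-dioxide (3-methyl-3-sulfolene) | CC1=CCS(=O)(=O)C1 | starting material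
6 | 2-lithio-3-methyl-2,5-dihydrothiophene 1,1-dioxide | [Li]C1C(C)=CCS1(=O)=O | intermediate
7 | 3-methyl-2-(trimethylsilyl)-2,5-dihydrothiophene 1,1-dioxide (racemic) | CC1=CCS(=O)(=O)C1[Si](C)(C)C | intermediate
8 | (E)-trimethyl(2-methylbuta-1,3-dien-1-yl)silane | C[Si](C)(C)/C=C(\C)C=C | intermediate
9 | (6aR,10aR)-1-methoxy-9-methyl-6a-(phenylsulfonyl)-10-(trimethylsilyl)-6a,7,10,10a-tetrahydro-6H-benzo[c]chromen-6-one (cis-fused, sulfonyl and H-10a on one face; C10 not defined) | O=C1Oc2cccc(OC)c2[C@@H]3C([Si](C)(C)C)C(C)=CC[C@]13S(=O)(=O)c1ccccc1 | intermediate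
10 | diiodosamarium enolate (trivalent samarium) of lactone 11 | I[Sm](I)OC1=C2CC=C(C)C([Si](C)(C)C)[C@H]2c3c(OC)cccc3O1 | intermediate
11 | (10aR)-1-methoxy-9-methyl-10-(trimethylsilyl)-6a,7,10,10a-tetrahydro-6H-benzo[c]chromen-6-one (C6a and C10 not defined) | O=C1Oc2cccc(OC)c2[C@@H]3C([Si](C)(C)C)C(C)=CCC13 | intermediate
12 | lithium enolate of lactone 11 | [Li]OC1=C2CC=C(C)C([Si](C)(C)C)[C@H]2c3c(OC)cccc3O1 | intermediate
13 | (6aS,10aS)-1-methoxy-6a,9-dimethyl-10-(trimethylsilyl)-6a,7,10,10a-tetrahydro-6H-benzo[c]chromen-6-one (cis-fused, 6a-methyl and H-10a on one face; C10 not defined) | O=C1Oc2cccc(OC)c2[C@@H]3C([Si](C)(C)C)C(C)=CC[C@]13C | intermediate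
14 | (6aS,10aS)-1-methoxy-6a,9-dimethyl-6a,7,8,10a-tetrahydro-6H-benzo[c]chromen-6-one | O=C1Oc2cccc(OC)c2[C@@H]3C=C(C)CC[C@]13C | intermediate
15 | (6aS,10aS)-1-methoxy-6a,9-dimethyl-6a,7,8,10a-tetrahydro-6H-benzo[c]chromen-6-ol (both C6 epimers) | OC1Oc2cccc(OC)c2[C@@H]3C=C(C)CC[C@]13C | intermediate
16 | (1S,2S)-2-(2-hydroxy-6-methoxyphenyl)-1,4-dimethylcyclohex-3-ene-1-carbaldehyde | O=C[C@@]1(C)CCC(C)=C[C@H]1c1c(OC)cccc1O | intermediate
17 | 2-[(1R,6R)-6-ethenyl-3,6-dimethylcyclohex-2-en-1-yl]-3-methoxyphenol | C=C[C@@]1(C)CCC(C)=C[C@H]1c1c(OC)cccc1O | intermediate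
18 | 7-hydroxy-2H-chromen-2-one (umbelliferone) | Oc1ccc2ccc(=O)oc2c1 | starting material
19 | 7-hydroxy-8-iodo-2H-chromen-2-one | Oc1ccc2ccc(=O)oc2c1I | intermediate
20 | 8-iodo-7-methoxy-2H-chromen-2-one | COc1ccc2ccc(=O)oc2c1I | intermediate
21 | 8-[(E)-2-[(1R,2R)-2-(2-hydroxy-6-methoxyphenyl)-1,4-dimethylcyclohex-3-en-1-yl]ethenyl]-7-methoxy-2H-chromen-2-one | COc1ccc2ccc(=O)oc2c1/C=C/[C@@]1(C)CCC(C)=C[C@H]1c1c(OC)cccc1O | intermediate
22 | 8-[(E)-2-[(1R,2R)-2-[2-hydroxy-3-(hydroxymethyl)-6-methoxyphenyl]-1,4-dimethylcyclohex-3-en-1-yl]ethenyl]-7-methoxy-2H-chromen-2-one | COc1ccc2ccc(=O)oc2c1/C=C/[C@@]1(C)CCC(C)=C[C@H]1c1c(OC)ccc(CO)c1O | intermediate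
23 | 2-hydroxy-4-methoxy-3-[(1R,6R)-6-[(E)-2-(7-methoxy-2-oxo-2H-chromen-8-yl)ethenyl]-3,6-dimethylcyclohex-2-en-1-yl]benzaldehyde | COc1ccc2ccc(=O)oc2c1/C=C/[C@@]1(C)CCC(C)=C[C@H]1c1c(OC)ccc(C=O)c1O | intermediate
24 | 6-formyl-3-methoxy-2-[(1R,6R)-6-[(E)-2-(7-methoxy-2-oxo-2H-chromen-8-yl)ethenyl]-3,6-dimethylcyclohex-2-en-1-yl]phenyl 2-(triphenylphosphoranylidene)acetate | COc1ccc2ccc(=O)oc2c1/C=C/[C@@]1(C)CCC(C)=C[C@H]1c1c(OC)ccc(C=O)c1OC(=O)C=P(c1ccccc1)(c1ccccc1)c1ccccc1 | intermediate
25 | 7-methoxy-8-[(E)-2-[(1R,2R)-2-(7-methoxy-2-oxo-2H-chromen-8-yl)-1,4-dimethylcyclohex-3-en-1-yl]ethenyl]-2H-chromen-2-one (CNP0156435.1) | COc1ccc2ccc(=O)oc2c1/C=C/[C@@]1(C)CCC(C)=C[C@H]1c1c(OC)ccc2ccc(=O)oc12 | target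

**Step count**

Total step count: 14.
Longest linear sequence: 11 steps (steps 2, 3, 4, 5, 6, 7, 8, 9, 12, 13, 14).

**Steps most likely to fail**

Step 4 (proposed new method).
- What may go wrong: the cycloaddition may stall, because the silicon-bearing diene terminus must bond to C4 next to the peri 5-methoxy group, which also donates into the enoate.
- The Lewis acid may instead trigger desilylative conjugate addition or protodesilylation of the diene.
- Face discrimination may be poor, because the chelate relies on a weakly basic sulfonyl oxygen.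
- Fallback, setting out from 4 and 8 and coming back at 9: the two are combined without a chiral catalyst in CH2Cl2 under 10–12 kbar at ambient temperature, conditions under which other 3-acceptor coumarins are known to accept dienes. This should give the racemic cis-fused adduct, rac-1-methoxy-9-methyl-6a-(phenylsulfonyl)-10-(trimethylsilyl)-6a,7,10,10a-tetrahydro-6H-benzo[c]chromen-6-one F1. Its enantiomers are then separated by preparative chromatography on a polysaccharide chiral stationary phase, and the (6aR,10aR) enantiomer is 9.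

Step 12.
- What may go wrong: carbopalladation of the neopentyl-type vinyl group by a doubly ortho-substituted arylpalladium species may be slow, so that reductive deiodination of the aryl iodide or interference by the free phenol takes over.
- Fallback, setting out from 15 and 20 and coming back at 21: lactol 15 reacts through its open aldehyde form in a Takai iodo-olefination (CrCl2, CHI3, THF, 0 °C to rt), which should give 2-[(1R,6S)-6-[(E)-2-iodoethenyl]-3,6-dimethylcyclohex-2-en-1-yl]-3-methoxyphenol F2. Iodide 20 is converted by Miyaura borylation (B2pin2, Pd(dppf)Cl2, KOAc, dioxane, 80 °C) into 7-methoxy-8-(4,4,5,5-tetramethyl-1,3,2-dioxaborolan-2-yl)-2H-chromen-2-one F3. Suzuki–Miyaura coupling of the two (Pd(PPh3)4, K3PO4, dioxane–water, 60 °C) should then give 21 with the E geometry retained.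

Step 6.
- What may go wrong: the aryl-lactone enolate may expel its phenoxide (ring opening to a ketene) or be methylated on oxygen faster than it is methylated at the hindered ring-fusion carbon.
- Fallback, setting out from 9 and coming back at 13: the samarium enolate is made from 9 with SmI2 in THF at −78 °C without an amine base and is trapped at once with monomeric formaldehyde in a Reformatsky-type aldol reaction, on the same face as the methylation. This should give (6aS,10aS)-6a-(hydroxymethyl)-1-methoxy-9-methyl-10-(trimethylsilyl)-6a,7,10,10a-tetrahydro-6H-benzo[c]chromen-6-one F4. Appel iodination (Ph3P, I2, imidazole, premixed, toluene, 60 °C) should give (6aR,10aS)-6a-(iodomethyl)-1-methoxy-9-methyl-10-(trimethylsilyl)-6a,7,10,10a-tetrahydro-6H-benzo[c]chromen-6-one F5, and radical reduction with n-Bu3SnH and AIBN in toluene at 80 °C should turn the iodomethyl group into the methyl group of 13.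

**Further compounds**

F1 | step 4 | rac-1-methoxy-9-methyl-6a-(phenylsulfonyl)-10-(trimethylsilyl)-6a,7,10,10a-tetrahydro-6H-benzo[c]chromen-6-one (racemic, cis-fused) | O=C1Oc2cccc(OC)c2C3C([Si](C)(C)C)C(C)=CCC13S(=O)(=O)c1ccccc1
F2 | step 12 | 2-[(1R,6S)-6-[(E)-2-iodoethenyl]-3,6-dimethylcyclohex-2-en-1-yl]-3-methoxyphenol | I/C=C/[C@@]1(C)CCC(C)=C[C@H]1c1c(OC)cccc1O
F3 | step 12 | 7-methoxy-8-(4,4,5,5-tetramethyl-1,3,2-dioxaborolan-2-yl)-2H-chromen-2-one | COc1ccc2ccc(=O)oc2c1B1OC(C)(C)C(C)(C)O1
F4 | step 6 | (6aS,10aS)-6a-(hydroxymethyl)-1-methoxy-9-methyl-10-(trimethylsilyl)-6a,7,10,10a-tetrahydro-6H-benzo[c]chromen-6-one (C10 not defined) | O=C1Oc2cccc(OC)c2[C@@H]3C([Si](C)(C)C)C(C)=CC[C@]13CO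
F5 | step 6 | (6aR,10aS)-6a-(iodomethyl)-1-methoxy-9-methyl-10-(trimethylsilyl)-6a,7,10,10a-tetrahydro-6H-benzo[c]chromen-6-one (C10 not defined) | O=C1Oc2cccc(OC)c2[C@@H]3C([Si](C)(C)C)C(C)=CC[C@]13CI
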